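**Retrosynthetic overview**
- Target 25 ⇒ butyrylation at C8 of the chromene, MOM removal and C-butyrylation of ring A ⇒ CH2-linked ring A triketone 21 ⇒ enol-ether hydrolysis ⇒ dienone 20.
- The strategy rests on ring A: a six-membered carbocycle with oxygen on C1, C3 and C5, the CH2–aryl group on C2 and a quaternary C6(CH3)2 next to the C1 carbonyl, so the ring is a cyclohexa-2,4-dienone that cannot aromatise.
- Key disconnection: ring A of 20 ⇒ cyclobutenone 4 (gives C1, C4, C5, C6) + siloxyalkyne 16 (gives C2, C3); C1–C2 and C3–C4 come from a [2+2] addition and C1–C6 is re-formed by 6π closure.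
- 16 ⇒ alkyne 13 ⇒ bis-MOM chromene 8 (lithiation at C6, propargylation) ⇒ phloroglucinol 5 + enal 6; 4 ⇒ dimethylketene (from 1) + ethoxyacetylene 2.
- Ring order: pyran ring of the chromene (step 2), the sacrificial four-membered ring (step 1), ring A last (step 7); both butyryl groups are added after ring A exists.

Key step: step 7

Remark: the target has no stereocentre; compounds 21–25 are mixtures of enol tautomers and are drawn in the tautomer of the given target SMILES.

**Step 1**
Reactants: 1 isobutyryl chloride; 2 ethoxyacetylene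
Product: 4 3-ethoxy-4,4-dimethylcyclobut-2-en-1-one, via dimethylketene 3 (not isolated)
Conditions: Et3N (1.2 equiv), 2 (2 equiv), CH2Cl2, reflux, slow addition of 1
Reagents that add atoms: none
Why: Et3N dehydrochlorinates 1 to dimethylketene, which adds the ynol ether in a thermal ketene–alkoxyalkyne [2+2] cycloaddition polarised so that the alkyne CH carbon bonds to the ketene carbonyl carbon, giving the 3-alkoxy-4,4-dimethylcyclobutenone.

**Step 2**
Reactants: 5 phloroglucinol; 6 3-methylbut-2-enal
Product: 7 2,2-dimethyl-2H-chromene-5,7-diol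
Conditions: pyridine, 110 °C, 5 in threefold excess
Reagents that add atoms: none
Why: Pyridine-mediated chromenylation (Knoevenagel-type C-alkylation of the phenol by the enal, dehydration to an ortho-quinone methide and oxa-6π electrocyclisation) can give only one mono-adduct from the symmetric 5, and the excess of 5 holds back a second annulation.

**Step 3**
Reactants: 7 2,2-dimethyl-2H-chromene-5,7-diol
Product: 8 5,7-bis(methoxymethoxy)-2,2-dimethyl-2H-chromene
Conditions: MOMCl (2.6 equiv), i-Pr2NEt, CH2Cl2, 0 °C → rt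
Reagents that add atoms: chloromethyl methyl ether (MOMCl), COCCl
Why: Standard O-alkylation of both phenols with MOMCl and a hindered amine base installs acetal groups that direct the later metalation and are removable with acid.

**Step 4**
Reactants: 8 5,7-bis(methoxymethoxy)-2,2-dimethyl-2H-chromene; 9 3-bromo-1-(trimethylsilyl)prop-1-yne
Product: 12 {3-[5,7-bis(methoxymethoxy)-2,2-dimethyl-2H-chromen-6-yl]prop-1-yn-1-yl}trimethylsilane, via aryllithium 10 (not isolated), via arylcopper 11 (not isolated)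
Conditions: n-BuLi, THF, 0 °C; CuBr·SMe2, −40 °C; 9, −40 °C → rt
Reagents that add atoms: none
Why: Directed ortho-metalation should remove C6–H, which lies between two chelating OCH2OCH3 groups, in preference to C8–H, and the derived arylcopper displaces bromide at the CH2 carbon of the silyl-capped propargyl bromide (SN2), the SiMe3 group blocking acetylide formation and attack at the alkyne terminus.

**Step 5**
Reactants: 12 {3-[5,7-bis(methoxymethoxy)-2,2-dimethyl-2H-chromen-6-yl]prop-1-yn-1-yl}trimethylsilane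
Product: 13 5,7-bis(methoxymethoxy)-2,2-dimethyl-6-(prop-2-yn-1-yl)-2H-chromene
Conditions: K2CO3 (0.2 equiv), MeOH–THF, 0 °C
Reagents that add atoms: none
Why: Methoxide-catalysed protodesilylation of the alkynylsilane is mild enough at 0 °C to leave the benzylic propargylic CH2 group unisomerised.

**Step 6**
Reactants: 13 5,7-bis(methoxymethoxy)-2,2-dimethyl-6-(prop-2-yn-1-yl)-2H-chromene
Product: 16 triisopropyl({3-[5,7-bis(methoxymethoxy)-2,2-dimethyl-2H-chromen-6-yl]prop-1-yn-1-yl}oxy)silane, via lithium acetylide 14 (not isolated), via lithium ynolate 15 (not isolated)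
Conditions: LiN(SiMe3)2 (2.2 equiv), THF, −78 °C; t-BuOOH (anhydrous, 1.1 equiv), −78 → 0 °C; TIPSOTf, −78 → 0 °C
Reagents that add atoms: tert-butyl hydroperoxide, CC(C)(C)OO; triisopropylsilyl trifluoromethanesulfonate (TIPSOTf), CC(C)[Si](OS(=O)(=O)C(F)(F)F)(C(C)C)C(C)C
Why: Oxygen transfer from LiOOt-Bu to the lithium acetylide gives the lithium ynolate, which the bulky silyl triflate traps on oxygen as the isolable triisopropylsilyl ynol ether (acetylide oxidation route to siloxyalkynes), the amide base removing only the acetylenic hydrogen.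

**Step 7**
Reactants: 4 3-ethoxy-4,4-dimethylcyclobut-2-en-1-one; 16 triisopropyl({3-[5,7-bis(methoxymethoxy)-2,2-dimethyl-2H-chromen-6-yl]prop-1-yn-1-yl}oxy)silane
Product: 20 2-{[5,7-bis(methoxymethoxy)-2,2-dimethyl-2H-chromen-6-yl]methyl}-5-ethoxy-6,6-dimethyl-3-[(triisopropylsilyl)oxy]cyclohexa-2,4-dien-1-one, via vinylketene 17 (not isolated), via vinylcyclobutenone 18 (not isolated), via dienylketene 19 (not isolated)
Conditions: toluene (1 M in 16), 4 (2.5 equiv), 100–110 °C, sealed tube, argon
Reagents that add atoms: none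
Why: Proposed new method: heating opens cyclobutenone 4 by 4π electrocyclic cleavage of its C(=O)–CMe2 bond to vinylketene 17; the alkyne carbon of 16 that carries the CH2–aryl group attacks the ketene carbonyl carbon and the siloxy carbon bonds to the ketene CH carbon ([2+2]), giving vinylcyclobutenone 18, which opens again (4π) to dienylketene 19. Ring A is then closed by a thermal disrotatory 6π electrocyclisation that joins the ketene carbon to the CMe2 terminus, and because that carbon carries two methyl groups and no hydrogen the ring cannot tautomerise to a phenol and stays as cyclohexa-2,4-dienone 20. The closest known reactions are the Danheiser benzannulation of cyclobutenones with siloxyalkynes (same first three events, ending in a phenol) and the thermal reclosure of the dienylketenes formed on photolysis of 6,6-disubstituted cyclohexa-2,4-dienones (same last event); their combination on a fully substituted diene terminus is what is new. No stereocentre is formed, since the CH centre of 18 is transient. The step needs the [2+2] regiochemistry, which the polarised ynol ether (electron-rich carbon remote from oxygen) secures against the electrophilic ketene carbon. It also needs capture of 17 and closure of 19 to outrun hydrogen shifts from their methyl groups, which a high concentration of 16, an excess of the cheap 4 and the lowest temperature at which 4 opens should favour, with relief of four-ring strain driving the sequence.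

**Step 8**
Reactants: 20 2-{[5,7-bis(methoxymethoxy)-2,2-dimethyl-2H-chromen-6-yl]methyl}-5-ethoxy-6,6-dimethyl-3-[(triisopropylsilyl)oxy]cyclohexa-2,4-dien-1-one
Product: 21 4-{[5,7-bis(methoxymethoxy)-2,2-dimethyl-2H-chromen-6-yl]methyl}-3,5-dihydroxy-6,6-dimethylcyclohexa-2,4-dien-1-one
Conditions: 1 M aq. HCl–THF (1:4), 0 °C → rt
Reagents that add atoms: water, O
Why: The silyl dienol ether (a vinylogous silyl ester) and the ethyl enol ether (a vinylogous ester) should hydrolyse in dilute aqueous acid at room temperature far faster than the aryl MOM acetals, so ring A is unveiled while the phenols stay protected and no formaldehyde equivalent is released next to the nucleophilic ring A carbon.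

**Step 9**
Reactants: 21 4-{[5,7-bis(methoxymethoxy)-2,2-dimethyl-2H-chromen-6-yl]methyl}-3,5-dihydroxy-6,6-dimethylcyclohexa-2,4-dien-1-one
Product: 23 2-butanoyl-4-{[5,7-bis(methoxymethoxy)-2,2-dimethyl-2H-chromen-6-yl]methyl}-3,5-dihydroxy-6,6-dimethylcyclohexa-2,4-dien-1-one, via enol butyrate 22 (not isolated)
Conditions: butyric acid, DCC, DMAP, CH2Cl2, rt
Reagents that add atoms: butyric acid, CCCC(=O)O
Why: Carbodiimide/DMAP C-acylation of a cyclic β-dicarbonyl compound: the activated acid O-acylates an enol oxygen and DMAP shuttles the acyl group to the only C–H carbon of ring A (O-to-C acyl migration), the chelated 2-acyl triketone being the thermodynamic sink and the chromene and MOM groups being inert under these neutral conditions.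

**Step 10**
Reactants: 23 2-butanoyl-4-{[5,7-bis(methoxymethoxy)-2,2-dimethyl-2H-chromen-6-yl]methyl}-3,5-dihydroxy-6,6-dimethylcyclohexa-2,4-dien-1-one
Product: 24 2-butanoyl-4-[(5,7-dihydroxy-2,2-dimethyl-2H-chromen-6-yl)methyl]-3,5-dihydroxy-6,6-dimethylcyclohexa-2,4-dien-1-one
Conditions: HCl (1.25 M in MeOH)–THF, 45 °C, argon sweep
Reagents that add atoms: none
Why: Acid-catalysed acetal exchange with methanol removes both MOM groups as volatile CH2(OMe)2, and ring A, now fully substituted, can no longer capture the transient methoxymethyl cation.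

**Step 11**
Reactants: 24 2-butanoyl-4-[(5,7-dihydroxy-2,2-dimethyl-2H-chromen-6-yl)methyl]-3,5-dihydroxy-6,6-dimethylcyclohexa-2,4-dien-1-one
Product: 25 target
Conditions: PrCOCl (1.5 equiv), AlCl3 (5 equiv), PhNO2–CH2Cl2, 0 °C → rt; ice-cold 1 M HCl
Reagents that add atoms: butyryl chloride, CCCC(=O)Cl
Why: Friedel–Crafts C-acylation of the phloroglucinol-type ring at its only free position C8 (ortho to O1 and to the 7-OH, para to the 5-OH), the acyl-triketone ring A being deactivated and fully substituted and the low temperature with a cold quench limiting acid-mediated addition to the chromene C3=C4 bond.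

**Compound list**
1 | isobutyryl chloride | CC(C)C(Cl)=O | starting material
2 | ethoxyacetylene | CCOC#C | starting material
3 | dimethylketene | CC(C)=C=O | intermediate
4 | 3-ethoxy-4,4-dimethylcyclobut-2-en-1-one | O=C1C=C(OCC)C1(C)C | intermediate
5 | phloroglucinol | Oc1cc(O)cc(O)c1 | starting material
6 | 3-methylbut-2-enal | CC(C)=CC=O | starting material
7 | 2,2-dimethyl-2H-chromene-5,7-diol | CC1(C)C=Cc2c(O)cc(O)cc2O1 | intermediate
8 | 5,7-bis(methoxymethoxy)-2,2-dimethyl-2H-chromene | COCOc1cc(OCOC)c2C=CC(C)(C)Oc2c1 | intermediate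
9 | 3-bromo-1-(trimethylsilyl)prop-1-yne | C[Si](C)(C)C#CCBr | starting material
10 | [5,7-bis(methoxymethoxy)-2,2-dimethyl-2H-chromen-6-yl]lithium | COCOc1cc2OC(C)(C)C=Cc2c(OCOC)c1[Li] | intermediate
11 | [5,7-bis(methoxymethoxy)-2,2-dimethyl-2H-chromen-6-yl]copper | COCOc1cc2OC(C)(C)C=Cc2c(OCOC)c1[Cu] | intermediate
12 | {3-[5,7-bis(methoxymethoxy)-2,2-dimethyl-2H-chromen-6-yl]prop-1-yn-1-yl}trimethylsilane | COCOc1cc2OC(C)(C)C=Cc2c(OCOC)c1CC#C[Si](C)(C)C | intermediate
13 | 5,7-bis(methoxymethoxy)-2,2-dimethyl-6-(prop-2-yn-1-yl)-2H-chromene | COCOc1cc2OC(C)(C)C=Cc2c(OCOC)c1CC#C | intermediate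
14 | lithium acetylide of 13 | COCOc1cc2OC(C)(C)C=Cc2c(OCOC)c1CC#C[Li] | intermediate
15 | lithium 3-[5,7-bis(methoxymethoxy)-2,2-dimethyl-2H-chromen-6-yl]prop-1-yn-1-olate | COCOc1cc2OC(C)(C)C=Cc2c(OCOC)c1CC#CO[Li] | intermediate
16 | triisopropyl({3-[5,7-bis(methoxymethoxy)-2,2-dimethyl-2H-chromen-6-yl]prop-1-yn-1-yl}oxy)silane | CC(C)[Si](OC#CCc1c(OCOC)c2c(cc1OCOC)OC(C)(C)C=C2)(C(C)C)C(C)C | intermediate
17 | 3-ethoxy-4-methylpenta-1,3-dien-1-one | O=C=CC(OCC)=C(C)C | intermediate
18 | 2-{[5,7-bis(methoxymethoxy)-2,2-dimethyl-2H-chromen-6-yl]methyl}-4-(1-ethoxy-2-methylprop-1-en-1-yl)-3-[(triisopropylsilyl)oxy]cyclobut-2-en-1-one (racemic, transient) | O=C1C(Cc2c(OCOC)c3c(cc2OCOC)OC(C)(C)C=C3)=C(O[Si](C(C)C)(C(C)C)C(C)C)C1C(OCC)=C(C)C | intermediate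
19 | (3E)-2-{[5,7-bis(methoxymethoxy)-2,2-dimethyl-2H-chromen-6-yl]methyl}-5-ethoxy-6-methyl-3-[(triisopropylsilyl)oxy]hepta-1,3,5-trien-1-one | O=C=C(Cc1c(OCOC)c2c(cc1OCOC)OC(C)(C)C=C2)/C(O[Si](C(C)C)(C(C)C)C(C)C)=C\C(OCC)=C(C)C | intermediate
20 | 2-{[5,7-bis(methoxymethoxy)-2,2-dimethyl-2H-chromen-6-yl]methyl}-5-ethoxy-6,6-dimethyl-3-[(triisopropylsilyl)oxy]cyclohexa-2,4-dien-1-one | O=C1C(Cc2c(OCOC)c3c(cc2OCOC)OC(C)(C)C=C3)=C(O[Si](C(C)C)(C(C)C)C(C)C)C=C(OCC)C1(C)C | intermediate
21 | 4-{[5,7-bis(methoxymethoxy)-2,2-dimethyl-2H-chromen-6-yl]methyl}-3,5-dihydroxy-6,6-dimethylcyclohexa-2,4-dien-1-one | O=C1C=C(O)C(Cc2c(OCOC)c3c(cc2OCOC)OC(C)(C)C=C3)=C(O)C1(C)C | intermediate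
22 | 6-{[5,7-bis(methoxymethoxy)-2,2-dimethyl-2H-chromen-6-yl]methyl}-5-hydroxy-4,4-dimethyl-3-oxocyclohexa-1,5-dien-1-yl butanoate | CCCC(=O)OC1=CC(=O)C(C)(C)C(O)=C1Cc1c(OCOC)c2c(cc1OCOC)OC(C)(C)C=C2 | intermediate
23 | 2-butanoyl-4-{[5,7-bis(methoxymethoxy)-2,2-dimethyl-2H-chromen-6-yl]methyl}-3,5-dihydroxy-6,6-dimethylcyclohexa-2,4-dien-1-one | CCCC(=O)C1=C(O)C(Cc2c(OCOC)c3c(cc2OCOC)OC(C)(C)C=C3)=C(O)C(C)(C)C1=O | intermediate
24 | 2-butanoyl-4-[(5,7-dihydroxy-2,2-dimethyl-2H-chromen-6-yl)methyl]-3,5-dihydroxy-6,6-dimethylcyclohexa-2,4-dien-1-one | CCCC(=O)C1=C(O)C(Cc2c(O)c3c(cc2O)OC(C)(C)C=C3)=C(O)C(C)(C)C1=O | intermediate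
25 | 2-butanoyl-4-[(8-butanoyl-5,7-dihydroxy-2,2-dimethyl-2H-chromen-6-yl)methyl]-3,5-dihydroxy-6,6-dimethylcyclohexa-2,4-dien-1-one | CCCC(=O)C1=C(O)C(Cc2c(O)c3c(c(C(=O)CCC)c2O)OC(C)(C)C=C3)=C(O)C(C)(C)C1=O | target

**Step count**
Total: 11 steps. Longest linear sequence: 10 steps (steps 2–11, from phloroglucinol 5); step 1 is a one-step branch.

**Steps most likely to fail**

1. Step 7. A hydrogen shift from a methyl group of the vinylketene or of the dienylketene may outrun capture by the alkyne or the 6π closure. The [2+2] addition may also take the wrong orientation, or the siloxyalkyne may isomerise on heating. The fallback builds ring A by Claisen chemistry; it sets out from 8 and returns at 21.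
 - Arylcopper 11, made from 8 as in step 4, is added in conjugate fashion to but-3-en-2-one (BF3·OEt2, THF, −78 °C) to give 4-[5,7-bis(methoxymethoxy)-2,2-dimethyl-2H-chromen-6-yl]butan-2-one F1 after aqueous work-up.
 - The kinetic methyl enolate of F1 (LiN(i-Pr)2, 2 equiv, THF, −78 °C) is acylated by dimethyl 2,2-dimethylmalonate in a crossed Claisen condensation to methyl 7-[5,7-bis(methoxymethoxy)-2,2-dimethyl-2H-chromen-6-yl]-2,2-dimethyl-3,5-dioxoheptanoate F2.
 - NaOMe in refluxing MeOH closes F2 by intramolecular Claisen condensation of C6 onto the ester, giving 21, from which steps 9–11 follow.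

2. Step 11. Acid may add to the chromene C3=C4 bond or oligomerise it, the Lewis acid may cleave or scramble the CH2 bridge between the two electron-rich rings, and acylation may compete at C3. The fallback brings both butyryl groups in before the rings are joined; it sets out from 5 and returns at 25.
 - Friedel–Crafts butyrylation of 5 (PrCOCl, AlCl3, PhNO2) gives 1-(2,4,6-trihydroxyphenyl)butan-1-one F3.
 - Geminal C-methylation of F3 (MeI, NaOMe, MeOH) gives 2-butanoyl-3,5-dihydroxy-6,6-dimethylcyclohexa-2,4-dien-1-one F4.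
 - F3 with MOMCl (2.2 equiv) and i-Pr2NEt gives 1-[2-hydroxy-4,6-bis(methoxymethoxy)phenyl]butan-1-one F5, in which only the chelated hydroxyl is free.
 - Chromenylation of F5 with enal 6 (ethylenediammonium diacetate, xylene, 140 °C) can close only onto that hydroxyl and gives 1-[5,7-bis(methoxymethoxy)-2,2-dimethyl-2H-chromen-8-yl]butan-1-one F6.
 - Methanolic HCl removes the MOM groups to give 1-(5,7-dihydroxy-2,2-dimethyl-2H-chromen-8-yl)butan-1-one F7.
 - Methylene bridging of F4 and F7 (aqueous formaldehyde, catalytic piperidine, MeOH, rt, F7 in excess) joins the ring A carbon to C6 of F7 and gives 25.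

3. Step 6. Oxygen transfer to the acetylide may be incomplete, base may isomerise the propargyl arene to the allene, and silylation may occur on carbon instead of oxygen. The fallback reaches the same ynolate by ester homologation; it sets out from 8 and returns at 16.
 - Aryllithium 10, made from 8 as in step 4, is quenched with I2 to give 6-iodo-5,7-bis(methoxymethoxy)-2,2-dimethyl-2H-chromene F8.
 - Coupling of F8 with BrZnCH2CO2Et (Pd2(dba)3, XPhos, THF, 60 °C) gives ethyl 2-[5,7-bis(methoxymethoxy)-2,2-dimethyl-2H-chromen-6-yl]acetate F9.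
 - Kowalski ester homologation of F9 (CH2Br2 with lithium 2,2,6,6-tetramethylpiperidide, THF, −78 °C; LiN(SiMe3)2; n-BuLi, −78 → −20 °C) gives lithium ynolate 15, which TIPSOTf silylates to 16.

**Further compounds**
F1 | step 7 | 4-[5,7-bis(methoxymethoxy)-2,2-dimethyl-2H-chromen-6-yl]butan-2-one | CC(=O)CCc1c(OCOC)cc2OC(C)(C)C=Cc2c1OCOC
F2 | step 7 | methyl 7-[5,7-bis(methoxymethoxy)-2,2-dimethyl-2H-chromen-6-yl]-2,2-dimethyl-3,5-dioxoheptanoate | COC(=O)C(C)(C)C(=O)CC(=O)CCc1c(OCOC)cc2OC(C)(C)C=Cc2c1OCOC
F3 | step 11 | 1-(2,4,6-trihydroxyphenyl)butan-1-one | CCCC(=O)c1c(O)cc(O)cc1O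
F4 | step 11 | 2-butanoyl-3,5-dihydroxy-6,6-dimethylcyclohexa-2,4-dien-1-one | CCCC(=O)C1=C(O)C=C(O)C(C)(C)C1=O
F5 | step 11 | 1-[2-hydroxy-4,6-bis(methoxymethoxy)phenyl]butan-1-one | CCCC(=O)c1c(O)cc(OCOC)cc1OCOC
F6 | step 11 | 1-[5,7-bis(methoxymethoxy)-2,2-dimethyl-2H-chromen-8-yl]butan-1-one | CCCC(=O)c1c(OCOC)cc(OCOC)c2C=CC(C)(C)Oc12
F7 | step 11 | 1-(5,7-dihydroxy-2,2-dimethyl-2H-chromen-8-yl)butan-1-one | CCCC(=O)c1c(O)cc(O)c2C=CC(C)(C)Oc12
F8 | step 6 | 6-iodo-5,7-bis(methoxymethoxy)-2,2-dimethyl-2H-chromene | COCOc1cc2OC(C)(C)C=Cc2c(OCOC)c1I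
F9 | step 6 | ethyl 2-[5,7-bis(methoxymethoxy)-2,2-dimethyl-2H-chromen-6-yl]acetate | CCOC(=O)Cc1c(OCOC)cc2OC(C)(C)C=Cc2c1OCOC
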